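The target is cut at C3–C3a and at the C–O bond of the C3 hydroxymethyl group. C3 of the dihydrofuran ring carries both the benzo-ring carbon C3a and an oxygenated exocyclic CH2, so a vinyl group can stand in for it. An aryl radical, generated at the iodine-bearing carbon of (R)-4-bromo-2-iodophenyl 1-(3,4,5-trimethoxyphenyl)allyl ether, closes the five-membered ring on the inner alkene carbon, and a nitroxide caps the terminal carbon with oxygen. One operation thus forms the ring, the C3–C3a bond, the CH2–O bond and the C3 stereocentre. C2 comes from an iridium-catalysed allylic etherification, and the bromide later carries the hydroxypropenyl chain.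

Key step: step 5

Stereochemical reading: the target is (2R,3S), with the C2 aryl and C3 hydroxymethyl groups trans. C2 is carried unchanged from the (R)-allyl ether 7, and the descriptors of 7 and 9 are consistent with the target.

Assumption: the ligand L in step 4 is (Ra,R,R)-O,O'-(1,1'-binaphthalene-2,2'-diyl) N,N-bis(1-phenylethyl)phosphoramidite, taken to deliver the (R)-ether. This sense of induction is not certain and should be confirmed on the first batch by chiral HPLC and correlation; the (Sa,S,S) antipode is used if the (S)-ether forms.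

Step 1
Reactants: 1 (E)-3,4,5-trimethoxycinnamic acid
Product: 2 methyl (E)-3,4,5-trimethoxycinnamate
Conditions: MeOH, H2SO4 (cat.), reflux
Reagents that add atoms: methanol, CO
Why: Fischer esterification in excess methanol under acid catalysis should drive the unhindered conjugated acid to its methyl ester, which makes the following hydride reduction clean.

Step 2
Reactants: 2 methyl (E)-3,4,5-trimethoxycinnamate
Product: 3 (E)-3-(3,4,5-trimethoxyphenyl)prop-2-en-1-ol
Conditions: DIBAL-H (2.5 equiv), CH2Cl2, −78 to 0 °C; Rochelle salt work-up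
Reagents that add atoms: none
Why: DIBAL-H reduction of an α,β-unsaturated ester is 1,2-selective at low temperature, so the (E)-allylic alcohol should form without saturation of the alkene.

Step 3
Reactants: 3 (E)-3-(3,4,5-trimethoxyphenyl)prop-2-en-1-ol
Product: 4 (E)-3-(3,4,5-trimethoxyphenyl)allyl methyl carbonate
Conditions: ClCO2Me, pyridine, CH2Cl2, 0 °C
Reagents that add atoms: methyl chloroformate, COC(=O)Cl
Why: Carbonate formation by acylation of the primary allylic alcohol with a chloroformate and pyridine is fast at 0 °C and installs the leaving group needed for allyl–iridium formation.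

Step 4
Reactants: 4 (E)-3-(3,4,5-trimethoxyphenyl)allyl methyl carbonate; 5 4-bromo-2-iodophenol
Product: 7 (R)-4-bromo-2-iodo-1-{[1-(3,4,5-trimethoxyphenyl)prop-2-en-1-yl]oxy}benzene, via sodium 4-bromo-2-iodophenolate 6 (not isolated)
Conditions: 5 (1.5 equiv), NaH, THF, 0 °C; then 4, [Ir(cod)Cl]2 (2 mol%), L (4 mol%; pre-activated with n-PrNH2, volatiles removed), THF, rt to 50 °C
Reagents that add atoms: none
Why: Iridium-catalysed asymmetric allylic etherification (a Tsuji–Trost-type substitution) should work because the cyclometallated iridium–phosphoramidite catalyst ionises the linear carbonate to an allyl complex that the aryloxide attacks at the aryl-bearing terminus, the ligand antipode fixing the new C–O stereocentre as (R), while the aryl iodide and bromide are inert to this catalyst.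

Step 5
Reactants: 7 (R)-4-bromo-2-iodo-1-{[1-(3,4,5-trimethoxyphenyl)prop-2-en-1-yl]oxy}benzene; 8 2,2,6,6-tetramethylpiperidin-1-oxyl (TEMPO)
Product: 9 1-{[(2R,3S)-5-bromo-2-(3,4,5-trimethoxyphenyl)-2,3-dihydrobenzofuran-3-yl]methoxy}-2,2,6,6-tetramethylpiperidine
Conditions: Bu3SnH (3 equiv, in portions), TEMPO (5 equiv), toluene, 70 °C
Reagents that add atoms: 2,2,6,6-tetramethylpiperidin-1-oxyl (compound 8), CC1(C)CCCC(C)(C)N1[O]
Why: TEMPO removes hydrogen from Bu3SnH to give the stannyl radical, which abstracts iodine from the aryl carbon ortho to oxygen; the aryl radical adds to the inner vinyl carbon to forge C3–C3a, and the primary radical left on the terminal carbon is captured by a second TEMPO at close to the diffusion limit, well ahead of hydrogen transfer from the stannane. The closest known reaction type is the tin hydride-mediated aryl radical–alkene cyclisation with in situ nitroxide trapping, established for 2-haloaryl allyl ethers and N-allyl-2-haloanilines. The dihydrofuran ring closes in the 5-exo-trig mode, the 6-endo path to a chroman being disfavoured for an unsubstituted vinyl terminus. The new C3 stereocentre is controlled by the existing (R) centre at C2: in the chair-like transition state the C2 aryl group sits pseudo-equatorial and the vinyl CH2 turns away from it to avoid allylic strain, so the CH2O group should end up trans to the aryl group, which is (3S). The step needs C–I over C–Br chemoselectivity and cyclisation ahead of direct trapping of the aryl radical; the first is secured by the weaker C–I bond (stannyl radicals abstract iodine orders of magnitude faster than bromine, and TEMPO scavenges stannyl radicals that would otherwise attack the bromide), the second by the very fast ring closure of 2-(allyloxy)aryl radicals.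

Step 6
Reactants: 9 1-{[(2R,3S)-5-bromo-2-(3,4,5-trimethoxyphenyl)-2,3-dihydrobenzofuran-3-yl]methoxy}-2,2,6,6-tetramethylpiperidine
Product: 10 [(2R,3S)-5-bromo-2-(3,4,5-trimethoxyphenyl)-2,3-dihydrobenzofuran-3-yl]methanol
Conditions: Zn dust, AcOH–THF–H2O (3:1:1), 50–70 °C
Reagents that add atoms: none
Why: Reductive N–O cleavage of the O-alkyl hydroxylamine by zinc in acetic acid (dissolving-metal reduction) should free the primary alcohol without touching the aryl bromide, the benzylic ether or either stereocentre.

Step 7
Reactants: 10 [(2R,3S)-5-bromo-2-(3,4,5-trimethoxyphenyl)-2,3-dihydrobenzofuran-3-yl]methanol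
Product: 11 methyl (E)-3-[(2R,3S)-3-(hydroxymethyl)-2-(3,4,5-trimethoxyphenyl)-2,3-dihydrobenzofuran-5-yl]acrylate
Conditions: methyl acrylate (3 equiv), Pd(OAc)2 (5 mol%), P(o-tol)3 (10 mol%), Et3N, DMF, 100 °C
Reagents that add atoms: methyl acrylate, C=CC(=O)OC
Why: Mizoroki–Heck coupling of the aryl bromide with an acrylate proceeds by syn-carbopalladation and syn-β-hydride elimination, which should give the (E)-cinnamate only, the free primary alcohol and the two ring stereocentres being spectators under the amine base.

Step 8
Reactants: 11 methyl (E)-3-[(2R,3S)-3-(hydroxymethyl)-2-(3,4,5-trimethoxyphenyl)-2,3-dihydrobenzofuran-5-yl]acrylate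
Product: 12 (E)-3-[(2R,3S)-3-(hydroxymethyl)-2-(3,4,5-trimethoxyphenyl)-2,3-dihydrobenzofuran-5-yl]prop-2-en-1-ol
Conditions: DIBAL-H (4 equiv), CH2Cl2, −78 to 0 °C; Rochelle salt work-up
Reagents that add atoms: none
Why: DIBAL-H reduction of the conjugated ester in the 1,2-sense should give the allylic alcohol (one extra equivalent is consumed by the free hydroxyl), leaving the (E)-alkene, the aryl ethers and both stereocentres untouched.

Compound list
1 | (E)-3,4,5-trimethoxycinnamic acid | COc1cc(/C=C/C(=O)O)cc(OC)c1OC | starting material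
2 | methyl (E)-3,4,5-trimethoxycinnamate | COC(=O)/C=C/c1cc(OC)c(OC)c(OC)c1 | intermediate
3 | (E)-3-(3,4,5-trimethoxyphenyl)prop-2-en-1-ol | OC/C=C/c1cc(OC)c(OC)c(OC)c1 | intermediate
4 | (E)-3-(3,4,5-trimethoxyphenyl)allyl methyl carbonate | COC(=O)OC/C=C/c1cc(OC)c(OC)c(OC)c1 | intermediate
5 | 4-bromo-2-iodophenol | Oc1ccc(Br)cc1I | starting material
6 | sodium 4-bromo-2-iodophenolate (formed in the flask, not isolated) | [Na+].[O-]c1ccc(Br)cc1I | intermediate
7 | (R)-4-bromo-2-iodo-1-{[1-(3,4,5-trimethoxyphenyl)prop-2-en-1-yl]oxy}benzene | COc1cc([C@@H](C=C)Oc2ccc(Br)cc2I)cc(OC)c1OC | intermediate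
8 | 2,2,6,6-tetramethylpiperidin-1-oxyl (TEMPO) | CC1(C)CCCC(C)(C)N1[O] | starting material
9 | 1-{[(2R,3S)-5-bromo-2-(3,4,5-trimethoxyphenyl)-2,3-dihydrobenzofuran-3-yl]methoxy}-2,2,6,6-tetramethylpiperidine | COc1cc([C@@H]2Oc3ccc(Br)cc3[C@H]2CON2C(C)(C)CCCC2(C)C)cc(OC)c1OC | intermediate
10 | [(2R,3S)-5-bromo-2-(3,4,5-trimethoxyphenyl)-2,3-dihydrobenzofuran-3-yl]methanol | COc1cc([C@@H]2Oc3ccc(Br)cc3[C@H]2CO)cc(OC)c1OC | intermediate
11 | methyl (E)-3-[(2R,3S)-3-(hydroxymethyl)-2-(3,4,5-trimethoxyphenyl)-2,3-dihydrobenzofuran-5-yl]acrylate | COc1cc([C@@H]2Oc3ccc(/C=C/C(=O)OC)cc3[C@H]2CO)cc(OC)c1OC | intermediate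
12 | (E)-3-[(2R,3S)-3-(hydroxymethyl)-2-(3,4,5-trimethoxyphenyl)-2,3-dihydrobenzofuran-5-yl]prop-2-en-1-ol | COc1cc([C@@H]2Oc3ccc(/C=C/CO)cc3[C@H]2CO)cc(OC)c1OC | target

Total step count: 8. Longest linear sequence: 8 steps (1 to 12); 5 and 8 enter as purchased materials.

Steps most likely to fail

Step 5. Facial control in the ring closure may be incomplete: the vinyl terminus can also close syn to the C2 aryl group, so the 2,3-cis epimer would accompany the trans product. Partial loss of bromine by over-reduction is a lesser concern. The fallback replaces kinetic control of C3 by thermodynamic control. It sets out from 9 as the mixture of C3 epimers. Oxidation with mCPBA (CH2Cl2, 0 °C; N-oxidation, then Cope-type elimination) should convert the alkoxyamines into the 3-carbaldehydes. The cis aldehyde (2R,3S)-5-bromo-2-(3,4,5-trimethoxyphenyl)-2,3-dihydrobenzofuran-3-carbaldehyde F1 is then equilibrated through its enolate with DBU (CH2Cl2, rt) to the more stable trans aldehyde (2R,3R)-5-bromo-2-(3,4,5-trimethoxyphenyl)-2,3-dihydrobenzofuran-3-carbaldehyde F2. F2 has the spatial arrangement of the target; its descriptor differs only because the formyl group outranks C2. Ring opening by β-elimination of the aryloxide would be a reverse 5-endo-trig process and is not expected to compete, so C2 should hold. NaBH4 (MeOH, 0 °C) then gives 10, where the route is rejoined.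

Step 4. The hindered, weakly nucleophilic ortho-iodophenoxide may attack the unsubstituted allyl terminus to give the linear ether, turnover may be slow, or re-ionisation of the branched ether may erode enantiomeric purity. The fallback takes the stereocentre from a reagent-controlled epoxidation and forms the C–O bond by Mitsunobu inversion. It sets out from 3. Sharpless asymmetric epoxidation (Ti(Oi-Pr)4, D-(−)-diisopropyl tartrate, t-BuOOH, 4 Å molecular sieves, CH2Cl2, −20 °C) should give [(2R,3R)-3-(3,4,5-trimethoxyphenyl)oxiran-2-yl]methanol F3. Iodination (PPh3, I2, imidazole, CH2Cl2) gives (2S,3R)-2-(iodomethyl)-3-(3,4,5-trimethoxyphenyl)oxirane F4. Zinc-mediated reductive opening (Zn, EtOH, reflux) gives (S)-1-(3,4,5-trimethoxyphenyl)prop-2-en-1-ol F5, the benzylic C–O bond staying intact. Mitsunobu etherification with phenol 5 (PPh3, DIAD, toluene, 0 °C) inverts this centre and comes back to the route at 7.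

Step 7. Oxidative addition to the electron-rich, para-alkoxy aryl bromide may be sluggish at the temperature the Heck reaction needs, with catalyst decomposition to palladium black and incomplete conversion. The fallback uses a Suzuki–Miyaura coupling that brings in the three-carbon chain already at the alcohol oxidation level. It sets out from 10. Coupling with commercial (E)-tert-butyldimethyl{[3-(4,4,5,5-tetramethyl-1,3,2-dioxaborolan-2-yl)allyl]oxy}silane (Pd(dppf)Cl2, K2CO3, dioxane–H2O, 80 °C) should give the silyl ether {(2R,3S)-5-[(E)-3-(tert-butyldimethylsilyloxy)prop-1-en-1-yl]-2-(3,4,5-trimethoxyphenyl)-2,3-dihydrobenzofuran-3-yl}methanol F6. TBAF (THF, rt) then releases the target 12 directly, so compound 11 and step 8 are bypassed.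

Further compounds
F1 | step 5 | (2R,3S)-5-bromo-2-(3,4,5-trimethoxyphenyl)-2,3-dihydrobenzofuran-3-carbaldehyde (2,3-cis) | COc1cc([C@@H]2Oc3ccc(Br)cc3[C@@H]2C=O)cc(OC)c1OC
F2 | step 5 | (2R,3R)-5-bromo-2-(3,4,5-trimethoxyphenyl)-2,3-dihydrobenzofuran-3-carbaldehyde (2,3-trans) | COc1cc([C@@H]2Oc3ccc(Br)cc3[C@H]2C=O)cc(OC)c1OC
F3 | step 4 | [(2R,3R)-3-(3,4,5-trimethoxyphenyl)oxiran-2-yl]methanol | OC[C@H]1O[C@@H]1c1cc(OC)c(OC)c(OC)c1
F4 | step 4 | (2S,3R)-2-(iodomethyl)-3-(3,4,5-trimethoxyphenyl)oxirane | IC[C@H]1O[C@@H]1c1cc(OC)c(OC)c(OC)c1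
F5 | step 4 | (S)-1-(3,4,5-trimethoxyphenyl)prop-2-en-1-ol | C=C[C@H](O)c1cc(OC)c(OC)c(OC)c1
F6 | step 7 | {(2R,3S)-5-[(E)-3-(tert-butyldimethylsilyloxy)prop-1-en-1-yl]-2-(3,4,5-trimethoxyphenyl)-2,3-dihydrobenzofuran-3-yl}methanol | COc1cc([C@@H]2Oc3ccc(/C=C/CO[Si](C)(C)C(C)(C)C)cc3[C@H]2CO)cc(OC)c1OC
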